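**Plan**

- Retrosynthesis: the C11′=C12′ olefin of the polyene is cut first (Horner–Wadsworth–Emmons). The furan-2(5H)-one ring is then cut twice, at C3=C4 and at O1–C5. The oxygen bridge O–C6 of the 7-oxabicyclo[2.2.1]heptane and the C4′–OH of the dihydroxy ring are both traced back to epoxides.
- Enabling feature: in the lactone ring, C2(=O)–C3 is a masked α-keto acid (C3 is the keto carbon) and O1–C5(=CH–chain)–C4H is a masked allenyl (propargyl) phosphonium. A carboxylate oxygen adds to the central allene carbon, which makes O1–C5 and keeps the exocyclic C5=CH. The ylide so formed at C4 lies five atoms from the C3 ketone, so a Wittig reaction closes the ring through the C3=C4 bond.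
- Forward order: (a) dihydroxycyclohexene ring, then chain extension to a C15 phosphonate; (b) epoxycyclohexane, keto-ester side arm, oxygen bridge, α-keto carboxylate; (c) C9 dienyne phosphonium salt; (d) annulation of (b) with (c) builds the butenolide; (e) acetal hydrolysis, olefination with (a), desilylation.
- Stereochemistry: in the oxabicycle, C3 comes from (4R,6R)-actinol, C5/C6 from Sharpless epoxidation anti to the silyloxy group, with inversion at C6 when the bridge forms. In the dihydroxy ring, C3′ comes from CBS reduction and C4′ from OH-directed epoxidation and E1cB opening (cis). E-olefins come from stabilised Wittig/HWE reagents and the (5Z)-ylidene from thermodynamic control.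

Key step: step 26

Assumption: the six starting materials (the racemic keto ester, the C5 phosphonate, (4R,6R)-actinol, the two acyl-stabilised ylides and (E)-3-methylpent-2-en-4-yn-1-ol) are taken as purchasable; ring atoms are cited by carotenoid locants (primed for the dihydroxy half) and the lactone as O1/C2–C5.

**Dihydroxy half (C15 phosphonate)**

Step 1
Reactants: 1 ethyl 2,6,6-trimethyl-4-oxocyclohex-2-ene-1-carboxylate (racemic)
Product: 2 ethyl (1RS,4S)-4-hydroxy-2,6,6-trimethylcyclohex-2-ene-1-carboxylate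
Conditions: (R)-Me-CBS (0.2 equiv), BH3·SMe2, THF, −20 °C; MeOH quench
Reagents that add atoms: none
Why: Corey–Bakshi–Shibata reduction, in which the (R)-oxazaborolidine–borane complex treats the alkenyl arm as the large group and delivers hydride to give the (S)-carbinol (future C3′) in both C1 epimers of the configurationally labile substrate, C1 being erased in step 3.

Step 2
Reactants: 2 ethyl (1RS,4S)-4-hydroxy-2,6,6-trimethylcyclohex-2-ene-1-carboxylate
Product: 3 ethyl (1R,2RS,5S,6S)-5-hydroxy-1,3,3-trimethyl-7-oxabicyclo[4.1.0]heptane-2-carboxylate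
Conditions: VO(acac)2 (2 mol%), t-BuOOH, CH2Cl2, 0 °C → rt
Reagents that add atoms: tert-butyl hydroperoxide CC(C)(C)OO
Why: Hydroxyl-directed vanadium-catalysed epoxidation, in which the vanadium alkoxide delivers oxygen to the trisubstituted alkene on the face of the OH group, so that the epoxide is cis to the carbinol in either ester epimer.

Step 3
Reactants: 3 ethyl (1R,2RS,5S,6S)-5-hydroxy-1,3,3-trimethyl-7-oxabicyclo[4.1.0]heptane-2-carboxylate
Product: 4 ethyl (3R,4S)-3,4-dihydroxy-2,6,6-trimethylcyclohex-1-ene-1-carboxylate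
Conditions: DBU (1.2 equiv), CH2Cl2, rt
Reagents that add atoms: none
Why: E1cB opening of a β,γ-epoxy ester, in which DBU removes the ester α-H and the enolate expels the epoxide oxygen from the β-carbon, so that both epimers converge on the conjugated ester and the retained C–O bond becomes the allylic C4′–OH cis to C3′–OH.

Step 4
Reactants: 4 ethyl (3R,4S)-3,4-dihydroxy-2,6,6-trimethylcyclohex-1-ene-1-carboxylate
Product: 5 ethyl (3R,4S)-2,6,6-trimethyl-3,4-bis(triethylsilyloxy)cyclohex-1-ene-1-carboxylate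
Conditions: TESCl, imidazole, DMAP (cat.), DMF, rt
Reagents that add atoms: chlorotriethylsilane CC[Si](Cl)(CC)CC
Why: Silyl ether formation on both secondary hydroxyls of the cis-diol, which masks the acid-sensitive allylic C4′–OH until the last step.

Step 5
Reactants: 5 ethyl (3R,4S)-2,6,6-trimethyl-3,4-bis(triethylsilyloxy)cyclohex-1-ene-1-carboxylate
Product: 6 [(3R,4S)-2,6,6-trimethyl-3,4-bis(triethylsilyloxy)cyclohex-1-en-1-yl]methanol
Conditions: DIBAL-H, CH2Cl2, −78 → −20 °C; aqueous work-up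
Reagents that add atoms: none
Why: DIBAL-H reduction of the hindered conjugated ester should proceed 1,2 to the allylic alcohol without touching the silyl ethers.

Step 6
Reactants: 6 [(3R,4S)-2,6,6-trimethyl-3,4-bis(triethylsilyloxy)cyclohex-1-en-1-yl]methanol
Product: 7 (3R,4S)-2,6,6-trimethyl-3,4-bis(triethylsilyloxy)cyclohex-1-ene-1-carbaldehyde
Conditions: activated MnO2, CH2Cl2, rt
Reagents that add atoms: none
Why: MnO2 oxidation is selective for the primary allylic alcohol and should give the enal without disturbing the silyloxy centres.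

Step 7
Reactants: 7 (3R,4S)-2,6,6-trimethyl-3,4-bis(triethylsilyloxy)cyclohex-1-ene-1-carbaldehyde; 8 ethyl (2E)-4-(diethoxyphosphoryl)-3-methylbut-2-enoate
Product: 9 ethyl (2E,4E)-3-methyl-5-[(3R,4S)-2,6,6-trimethyl-3,4-bis(triethylsilyloxy)cyclohex-1-en-1-yl]penta-2,4-dienoate
Conditions: NaH, THF, 0 °C → rt
Reagents that add atoms: none
Why: Horner–Wadsworth–Emmons olefination of the non-enolisable aldehyde with the vinylogous phosphonate anion should give mainly the (2E,4E)-dienoate, the minor 2Z isomer being removable by chromatography.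

Step 8
Reactants: 9 ethyl (2E,4E)-3-methyl-5-[(3R,4S)-2,6,6-trimethyl-3,4-bis(triethylsilyloxy)cyclohex-1-en-1-yl]penta-2,4-dienoate
Product: 10 (2E,4E)-3-methyl-5-[(3R,4S)-2,6,6-trimethyl-3,4-bis(triethylsilyloxy)cyclohex-1-en-1-yl]penta-2,4-dien-1-ol
Conditions: DIBAL-H, CH2Cl2, −78 °C; aqueous work-up
Reagents that add atoms: none
Why: DIBAL-H reduces the dienoate 1,2 to the primary allylic alcohol with the double-bond geometry unchanged.

Step 9
Reactants: 10 (2E,4E)-3-methyl-5-[(3R,4S)-2,6,6-trimethyl-3,4-bis(triethylsilyloxy)cyclohex-1-en-1-yl]penta-2,4-dien-1-ol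
Product: 11 (3R,4S)-1-[(1E,3E)-5-bromo-3-methylpenta-1,3-dien-1-yl]-2,6,6-trimethyl-3,4-bis(triethylsilyloxy)cyclohex-1-ene
Conditions: CBr4, PPh3, CH2Cl2, −20 °C; used at once
Reagents that add atoms: carbon tetrabromide BrC(Br)(Br)Br
Why: Appel bromination converts the dienyl alcohol into the primary allylic bromide under neutral conditions that the silyl ethers tolerate.

Step 10
Reactants: 11 (3R,4S)-1-[(1E,3E)-5-bromo-3-methylpenta-1,3-dien-1-yl]-2,6,6-trimethyl-3,4-bis(triethylsilyloxy)cyclohex-1-ene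
Product: 12 diethyl {(2E,4E)-3-methyl-5-[(3R,4S)-2,6,6-trimethyl-3,4-bis(triethylsilyloxy)cyclohex-1-en-1-yl]penta-2,4-dien-1-yl}phosphonate
Conditions: P(OEt)3, toluene, 70 °C
Reagents that add atoms: triethyl phosphite CCOP(OCC)OCC
Why: Michaelis–Arbuzov reaction at the unhindered primary allylic carbon (SN2, the trisubstituted terminus blocking SN2′) gives the phosphonate for the final E-selective olefination.

**Oxabicyclic half (α-keto carboxylate)**

Step 11
Reactants: 13 (4R,6R)-4-hydroxy-2,2,6-trimethylcyclohexan-1-one (actinol)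
Product: 14 (4R,6R)-2,2,6-trimethyl-4-(triethylsilyloxy)cyclohexan-1-one
Conditions: TESCl, imidazole, DMF, rt
Reagents that add atoms: chlorotriethylsilane CC[Si](Cl)(CC)CC
Why: Silyl ether formation protects the chiral-pool carbinol (future C3) for the enolate and hydride steps.

Step 12
Reactants: 14 (4R,6R)-2,2,6-trimethyl-4-(triethylsilyloxy)cyclohexan-1-one
Product: 15 (4R)-2,6,6-trimethyl-4-(triethylsilyloxy)cyclohex-1-en-1-yl trifluoromethanesulfonate
Conditions: LDA, THF, −78 °C; PhNTf2, −78 °C → rt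
Reagents that add atoms: N-phenylbis(trifluoromethanesulfonimide) O=S(=O)(N(c1ccccc1)S(=O)(=O)C(F)(F)F)C(F)(F)F
Why: Enol triflate formation, in which enolisation is possible only towards the methine carbon (the other α-carbon is quaternary) and O-triflation fixes the tetrasubstituted C5=C6 double bond.

Step 13
Reactants: 15 (4R)-2,6,6-trimethyl-4-(triethylsilyloxy)cyclohex-1-en-1-yl trifluoromethanesulfonate
Product: 16 methyl (4R)-2,6,6-trimethyl-4-(triethylsilyloxy)cyclohex-1-ene-1-carboxylate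
Conditions: Pd(OAc)2 (5 mol%), PPh3, CO (1 atm), MeOH, Et3N, DMF, 60 °C
Reagents that add atoms: carbon monoxide [C-]#[O+]; methanol CO
Why: Palladium-catalysed methoxycarbonylation of the vinyl triflate (oxidative addition, CO insertion, methanolysis) installs C7 at the ester oxidation level.

Step 14
Reactants: 16 methyl (4R)-2,6,6-trimethyl-4-(triethylsilyloxy)cyclohex-1-ene-1-carboxylate
Product: 17 [(4R)-2,6,6-trimethyl-4-(triethylsilyloxy)cyclohex-1-en-1-yl]methanol
Conditions: DIBAL-H, CH2Cl2, −78 → 0 °C; aqueous work-up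
Reagents that add atoms: none
Why: DIBAL-H reduction gives the tetrasubstituted primary allylic alcohol required for directed asymmetric epoxidation.

Step 15
Reactants: 17 [(4R)-2,6,6-trimethyl-4-(triethylsilyloxy)cyclohex-1-en-1-yl]methanol
Product: 18 [(1R,4S,6R)-2,2,6-trimethyl-4-(triethylsilyloxy)-7-oxabicyclo[4.1.0]heptan-1-yl]methanol
Conditions: Ti(OiPr)4, D-(−)-diethyl tartrate, t-BuOOH, 4 Å MS, CH2Cl2, −20 °C
Reagents that add atoms: tert-butyl hydroperoxide CC(C)(C)OO
Why: Sharpless asymmetric epoxidation, in which the titanium–D-(−)-tartrate complex delivers oxygen to the alkene face opposite the silyloxy group (reagent control) and so sets C5 and C6 of the anti-epoxide.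

Step 16
Reactants: 18 [(1R,4S,6R)-2,2,6-trimethyl-4-(triethylsilyloxy)-7-oxabicyclo[4.1.0]heptan-1-yl]methanol
Product: 19 (1S,4S,6R)-2,2,6-trimethyl-4-(triethylsilyloxy)-7-oxabicyclo[4.1.0]heptane-1-carbaldehyde
Conditions: TPAP (5 mol%), NMO, 4 Å MS, CH2Cl2, rt
Reagents that add atoms: none
Why: Ley–Griffith oxidation gives the non-enolisable epoxy aldehyde under neutral conditions that spare the epoxide and the silyl ether.

Step 17
Reactants: 19 (1S,4S,6R)-2,2,6-trimethyl-4-(triethylsilyloxy)-7-oxabicyclo[4.1.0]heptane-1-carbaldehyde; 20 ethyl 2-oxo-3-(triphenyl-λ5-phosphanylidene)propanoate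
Product: 21 ethyl (3E)-2-oxo-4-[(1S,4S,6R)-2,2,6-trimethyl-4-(triethylsilyloxy)-7-oxabicyclo[4.1.0]heptan-1-yl]but-3-enoate
Conditions: toluene, 80 °C
Reagents that add atoms: none
Why: Wittig olefination with the stabilised acyl ylide gives the E-enone and places the complete C2/C3 α-keto ester unit of the future lactone on the end group in one step.

Step 18
Reactants: 21 ethyl (3E)-2-oxo-4-[(1S,4S,6R)-2,2,6-trimethyl-4-(triethylsilyloxy)-7-oxabicyclo[4.1.0]heptan-1-yl]but-3-enoate
Product: 23 ethyl (3E)-4-[(1R,2R,4S)-2-hydroxy-2,6,6-trimethyl-7-oxabicyclo[2.2.1]heptan-1-yl]-2-oxobut-3-enoate, via hydroxy epoxide 22 (not isolated)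
Conditions: p-TsOH·H2O (0.1 equiv), THF–H2O (10:1), 0 °C → rt
Reagents that add atoms: none
Why: Acid cleaves the triethylsilyl ether and the freed C3–OH, held anti to the epoxide, opens the protonated γ,δ-epoxy enone at the allylic carbon C6 from the rear (intramolecular SN2-type epoxide opening, the reaction type used for 3,6-epoxy-5-hydroxy carotenoid end groups), so that C6 is inverted, C5 keeps its oxygen as the tertiary alcohol and the electron-poor side arm blocks the furanoid rearrangement.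

Step 19
Reactants: 23 ethyl (3E)-4-[(1R,2R,4S)-2-hydroxy-2,6,6-trimethyl-7-oxabicyclo[2.2.1]heptan-1-yl]-2-oxobut-3-enoate
Product: 24 caesium (3E)-4-[(1R,2R,4S)-2-hydroxy-2,6,6-trimethyl-7-oxabicyclo[2.2.1]heptan-1-yl]-2-oxobut-3-enoate
Conditions: CsOH·H2O (1.0 equiv), THF–H2O, 0 °C; freeze-dry
Reagents that add atoms: caesium hydroxide [Cs+].[OH-]
Why: Saponification of the very electrophilic α-keto ester with one equivalent of hydroxide at 0 °C should give the carboxylate salt directly in the form needed for the annulation.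

**C9 phosphonium salt**

Step 20
Reactants: 25 (2E)-3-methylpent-2-en-4-yn-1-ol
Product: 26 (2E)-3-methylpent-2-en-4-ynal
Conditions: activated MnO2, CH2Cl2, rt
Reagents that add atoms: none
Why: MnO2 oxidation of the primary allylic alcohol gives the enynal with the E geometry retained.

Step 21
Reactants: 26 (2E)-3-methylpent-2-en-4-ynal; 27 (triphenyl-λ5-phosphanylidene)acetaldehyde
Product: 28 (2E,4E)-5-methylhepta-2,4-dien-6-ynal
Conditions: toluene, 60 °C (slight deficit of 27)
Reagents that add atoms: none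
Why: Wittig two-carbon homologation with the formyl-stabilised ylide gives the E-enal, and the deficit of ylide limits a second homologation.

Step 22
Reactants: 28 (2E,4E)-5-methylhepta-2,4-dien-6-ynal
Product: 29 (3E,5E)-7,7-dimethoxy-3-methylhepta-3,5-dien-1-yne
Conditions: HC(OMe)3, Amberlyst-15 (cat.), CH2Cl2, 0 °C
Reagents that add atoms: trimethyl orthoformate COC(OC)OC
Why: Acid-catalysed acetalisation with the orthoformate masks the aldehyde for the organolithium and ylide chemistry that follows.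

Step 23
Reactants: 29 (3E,5E)-7,7-dimethoxy-3-methylhepta-3,5-dien-1-yne
Product: 30 (4E,6E)-8,8-dimethoxy-4-methylocta-4,6-dien-2-yn-1-ol
Conditions: n-BuLi, THF, −78 °C; (CH2O)n, −78 °C → rt; H2O
Reagents that add atoms: formaldehyde (as paraformaldehyde) C=O
Why: Addition of the lithium acetylide to formaldehyde gives the propargylic alcohol whose new carbon is the future C4 of the lactone.

Step 24
Reactants: 30 (4E,6E)-8,8-dimethoxy-4-methylocta-4,6-dien-2-yn-1-ol
Product: 31 (2E,4E)-8-bromo-1,1-dimethoxy-5-methylocta-2,4-dien-6-yne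
Conditions: CBr4, PPh3, 2,6-lutidine, CH2Cl2, −20 °C
Reagents that add atoms: carbon tetrabromide BrC(Br)(Br)Br
Why: Appel bromination under buffered neutral conditions gives the propargylic bromide without loss of the acid-labile acetal.

Step 25
Reactants: 31 (2E,4E)-8-bromo-1,1-dimethoxy-5-methylocta-2,4-dien-6-yne
Product: 32 [(4E,6E)-8,8-dimethoxy-4-methylocta-4,6-dien-2-yn-1-yl]triphenylphosphonium bromide
Conditions: PPh3, toluene, rt, dark
Reagents that add atoms: triphenylphosphine c1ccc(cc1)P(c1ccccc1)c1ccccc1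
Why: SN2 quaternisation of triphenylphosphine by the propargylic bromide gives the propargylphosphonium salt, the latent allenylphosphonium and ylide partner of the key step.

**Union and completion**

Step 26
Reactants: 24 caesium (3E)-4-[(1R,2R,4S)-2-hydroxy-2,6,6-trimethyl-7-oxabicyclo[2.2.1]heptan-1-yl]-2-oxobut-3-enoate; 32 [(4E,6E)-8,8-dimethoxy-4-methylocta-4,6-dien-2-yn-1-yl]triphenylphosphonium bromide
Product: 35 (5Z)-5-[(2E,4E)-6,6-dimethoxy-2-methylhexa-2,4-dien-1-ylidene]-3-{(E)-2-[(1R,2R,4S)-2-hydroxy-2,6,6-trimethyl-7-oxabicyclo[2.2.1]heptan-1-yl]ethenyl}furan-2(5H)-one, via allenylphosphonium carboxylate 33 (not isolated), via acyloxyallyl ylide 34 (not isolated)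
Conditions: Et3N (0.2 equiv), MeCN (0.01 M), 0 °C → rt; then I2 (1 mol%), CH2Cl2, daylight
Reagents that add atoms: none
Why: Proposed new method: salt metathesis and base-mediated propargyl-to-allenyl isomerisation of 32 give the ion pair 33, whose α-keto carboxylate adds through oxygen to the central allene carbon (β to P+) to form O1–C5 and the acyloxyallyl ylide 34; the ylide carbon (C4) then attacks the keto carbonyl (C3) five atoms away and loses Ph3P=O, so that the C3=C4 bond closes the furan-2(5H)-one ring. The closest known reaction type is the Schweizer annulation (conjugate addition of a carbonyl-bearing nucleophile to a vinylphosphonium salt followed by intramolecular Wittig ring closure, as in the 2,5-dihydrofuran synthesis from acyloin alkoxides), combined with the known addition of heteronucleophiles to the central carbon of propargyl/allenylphosphonium salts. The ring closes by 5-exo-trig attack of the ylide carbon on the ketone C=O and is made irreversible by extrusion of the phosphine oxide. No stereocentre is formed; the new stereo-element is the exocyclic C5=CH bond, whose Z geometry (chain syn to O1, away from the PPh3-bearing C4 in 34 and from C4–H in 35) is the thermodynamic one and is secured by reversible C-protonation of 34 and by the iodine-catalysed equilibration in the work-up. The step needs attack at the central allene carbon and Wittig reaction at the ketone and not at the ester carbonyl; the P+-polarised C4=C5 π bond and the much higher electrophilicity and five-ring proximity of the α-keto carbonyl should secure both. The tertiary alcohol, the acetal and the oxygen bridge are inert to catalytic Et3N in MeCN, and high dilution disfavours intermolecular Wittig reaction.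

Step 27
Reactants: 35 (5Z)-5-[(2E,4E)-6,6-dimethoxy-2-methylhexa-2,4-dien-1-ylidene]-3-{(E)-2-[(1R,2R,4S)-2-hydroxy-2,6,6-trimethyl-7-oxabicyclo[2.2.1]heptan-1-yl]ethenyl}furan-2(5H)-one
Product: 36 (2E,4E,6Z)-6-[4-{(E)-2-[(1R,2R,4S)-2-hydroxy-2,6,6-trimethyl-7-oxabicyclo[2.2.1]heptan-1-yl]ethenyl}-5-oxofuran-2(5H)-ylidene]-5-methylhexa-2,4-dienal
Conditions: PPTS (cat.), acetone–H2O (10:1), rt
Reagents that add atoms: water O
Why: Mild acid hydrolysis of the conjugated dimethyl acetal releases the trienal under conditions that should leave the ylidene lactone, the tertiary alcohol and the oxygen bridge untouched.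

Step 28
Reactants: 12 diethyl {(2E,4E)-3-methyl-5-[(3R,4S)-2,6,6-trimethyl-3,4-bis(triethylsilyloxy)cyclohex-1-en-1-yl]penta-2,4-dien-1-yl}phosphonate; 36 (2E,4E,6Z)-6-[4-{(E)-2-[(1R,2R,4S)-2-hydroxy-2,6,6-trimethyl-7-oxabicyclo[2.2.1]heptan-1-yl]ethenyl}-5-oxofuran-2(5H)-ylidene]-5-methylhexa-2,4-dienal
Product: 37 (5Z)-5-{(2E,4E,6E,8E,10E)-2,9-dimethyl-11-[(3R,4S)-2,6,6-trimethyl-3,4-bis(triethylsilyloxy)cyclohex-1-en-1-yl]undeca-2,4,6,8,10-pentaen-1-ylidene}-3-{(E)-2-[(1R,2R,4S)-2-hydroxy-2,6,6-trimethyl-7-oxabicyclo[2.2.1]heptan-1-yl]ethenyl}furan-2(5H)-one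
Conditions: 12, NaHMDS, THF, −78 °C; then 36, −78 → −20 °C
Reagents that add atoms: none
Why: Horner–Wadsworth–Emmons olefination, in which the allylic phosphonate anion adds to the aldehyde at low temperature and loss of phosphate should give the new C11′=C12′ bond mainly E, the tertiary alcohol being too weak an acid to quench the anion.

Step 29
Reactants: 37 (5Z)-5-{(2E,4E,6E,8E,10E)-2,9-dimethyl-11-[(3R,4S)-2,6,6-trimethyl-3,4-bis(triethylsilyloxy)cyclohex-1-en-1-yl]undeca-2,4,6,8,10-pentaen-1-ylidene}-3-{(E)-2-[(1R,2R,4S)-2-hydroxy-2,6,6-trimethyl-7-oxabicyclo[2.2.1]heptan-1-yl]ethenyl}furan-2(5H)-one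
Product: 38 (5Z)-5-{(2E,4E,6E,8E,10E)-11-[(3R,4S)-3,4-dihydroxy-2,6,6-trimethylcyclohex-1-en-1-yl]-2,9-dimethylundeca-2,4,6,8,10-pentaen-1-ylidene}-3-{(E)-2-[(1R,2R,4S)-2-hydroxy-2,6,6-trimethyl-7-oxabicyclo[2.2.1]heptan-1-yl]ethenyl}furan-2(5H)-one (CNP0216838.1)
Conditions: HF·pyridine, pyridine, THF, 0 °C → rt, dark
Reagents that add atoms: none
Why: Fluoride-mediated cleavage of both triethylsilyl ethers under pyridine-buffered conditions should avoid ionisation of the allylic C4′–O bond and opening of the lactone.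

**Compound list**

1 | ethyl 2,6,6-trimethyl-4-oxocyclohex-2-ene-1-carboxylate (racemic) | CCOC(=O)C1C(C)=CC(=O)CC1(C)C | starting material
2 | ethyl (1RS,4S)-4-hydroxy-2,6,6-trimethylcyclohex-2-ene-1-carboxylate | CCOC(=O)C1C(C)=C[C@@H](O)CC1(C)C | intermediate
3 | ethyl (1R,2RS,5S,6S)-5-hydroxy-1,3,3-trimethyl-7-oxabicyclo[4.1.0]heptane-2-carboxylate | CCOC(=O)C1C(C)(C)C[C@H](O)[C@@H]2O[C@]12C | intermediate
4 | ethyl (3R,4S)-3,4-dihydroxy-2,6,6-trimethylcyclohex-1-ene-1-carboxylate | CCOC(=O)C1=C(C)[C@@H](O)[C@@H](O)CC1(C)C | intermediate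
5 | ethyl (3R,4S)-2,6,6-trimethyl-3,4-bis(triethylsilyloxy)cyclohex-1-ene-1-carboxylate | CCOC(=O)C1=C(C)[C@@H](O[Si](CC)(CC)CC)[C@@H](O[Si](CC)(CC)CC)CC1(C)C | intermediate
6 | [(3R,4S)-2,6,6-trimethyl-3,4-bis(triethylsilyloxy)cyclohex-1-en-1-yl]methanol | OCC1=C(C)[C@@H](O[Si](CC)(CC)CC)[C@@H](O[Si](CC)(CC)CC)CC1(C)C | intermediate
7 | (3R,4S)-2,6,6-trimethyl-3,4-bis(triethylsilyloxy)cyclohex-1-ene-1-carbaldehyde | O=CC1=C(C)[C@@H](O[Si](CC)(CC)CC)[C@@H](O[Si](CC)(CC)CC)CC1(C)C | intermediate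
8 | ethyl (2E)-4-(diethoxyphosphoryl)-3-methylbut-2-enoate | CCOC(=O)/C=C(\C)CP(=O)(OCC)OCC | starting material
9 | ethyl (2E,4E)-3-methyl-5-[(3R,4S)-2,6,6-trimethyl-3,4-bis(triethylsilyloxy)cyclohex-1-en-1-yl]penta-2,4-dienoate | CCOC(=O)/C=C(C)/C=C/C1=C(C)[C@@H](O[Si](CC)(CC)CC)[C@@H](O[Si](CC)(CC)CC)CC1(C)C | intermediate
10 | (2E,4E)-3-methyl-5-[(3R,4S)-2,6,6-trimethyl-3,4-bis(triethylsilyloxy)cyclohex-1-en-1-yl]penta-2,4-dien-1-ol | OC/C=C(C)/C=C/C1=C(C)[C@@H](O[Si](CC)(CC)CC)[C@@H](O[Si](CC)(CC)CC)CC1(C)C | intermediate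
11 | (3R,4S)-1-[(1E,3E)-5-bromo-3-methylpenta-1,3-dien-1-yl]-2,6,6-trimethyl-3,4-bis(triethylsilyloxy)cyclohex-1-ene | BrC/C=C(C)/C=C/C1=C(C)[C@@H](O[Si](CC)(CC)CC)[C@@H](O[Si](CC)(CC)CC)CC1(C)C | intermediate
12 | diethyl {(2E,4E)-3-methyl-5-[(3R,4S)-2,6,6-trimethyl-3,4-bis(triethylsilyloxy)cyclohex-1-en-1-yl]penta-2,4-dien-1-yl}phosphonate | CCOP(=O)(OCC)C/C=C(C)/C=C/C1=C(C)[C@@H](O[Si](CC)(CC)CC)[C@@H](O[Si](CC)(CC)CC)CC1(C)C | intermediate
13 | (4R,6R)-4-hydroxy-2,2,6-trimethylcyclohexan-1-one (actinol) | O=C1C(C)(C)C[C@H](O)C[C@H]1C | starting material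
14 | (4R,6R)-2,2,6-trimethyl-4-(triethylsilyloxy)cyclohexan-1-one | O=C1C(C)(C)C[C@H](O[Si](CC)(CC)CC)C[C@H]1C | intermediate
15 | (4R)-2,6,6-trimethyl-4-(triethylsilyloxy)cyclohex-1-en-1-yl trifluoromethanesulfonate | CC1=C(OS(=O)(=O)C(F)(F)F)C(C)(C)C[C@H](O[Si](CC)(CC)CC)C1 | intermediate
16 | methyl (4R)-2,6,6-trimethyl-4-(triethylsilyloxy)cyclohex-1-ene-1-carboxylate | COC(=O)C1=C(C)C[C@@H](O[Si](CC)(CC)CC)CC1(C)C | intermediate
17 | [(4R)-2,6,6-trimethyl-4-(triethylsilyloxy)cyclohex-1-en-1-yl]methanol | OCC1=C(C)C[C@@H](O[Si](CC)(CC)CC)CC1(C)C | intermediate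
18 | [(1R,4S,6R)-2,2,6-trimethyl-4-(triethylsilyloxy)-7-oxabicyclo[4.1.0]heptan-1-yl]methanol (epoxide anti to the silyloxy group) | OC[C@]12O[C@]2(C)C[C@@H](O[Si](CC)(CC)CC)CC1(C)C | intermediate
19 | (1S,4S,6R)-2,2,6-trimethyl-4-(triethylsilyloxy)-7-oxabicyclo[4.1.0]heptane-1-carbaldehyde | O=C[C@]12O[C@]2(C)C[C@@H](O[Si](CC)(CC)CC)CC1(C)C | intermediate
20 | ethyl 2-oxo-3-(triphenyl-λ5-phosphanylidene)propanoate | CCOC(=O)C(=O)C=P(c1ccccc1)(c1ccccc1)c1ccccc1 | starting material
21 | ethyl (3E)-2-oxo-4-[(1S,4S,6R)-2,2,6-trimethyl-4-(triethylsilyloxy)-7-oxabicyclo[4.1.0]heptan-1-yl]but-3-enoate | CCOC(=O)C(=O)/C=C/[C@]12O[C@]2(C)C[C@@H](O[Si](CC)(CC)CC)CC1(C)C | intermediate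
22 | ethyl (3E)-4-[(1S,4S,6R)-4-hydroxy-2,2,6-trimethyl-7-oxabicyclo[4.1.0]heptan-1-yl]-2-oxobut-3-enoate | CCOC(=O)C(=O)/C=C/[C@]12O[C@]2(C)C[C@@H](O)CC1(C)C | intermediate
23 | ethyl (3E)-4-[(1R,2R,4S)-2-hydroxy-2,6,6-trimethyl-7-oxabicyclo[2.2.1]heptan-1-yl]-2-oxobut-3-enoate | CCOC(=O)C(=O)/C=C/[C@@]12O[C@@H](CC1(C)C)C[C@@]2(C)O | intermediate
24 | caesium (3E)-4-[(1R,2R,4S)-2-hydroxy-2,6,6-trimethyl-7-oxabicyclo[2.2.1]heptan-1-yl]-2-oxobut-3-enoate | [Cs+].[O-]C(=O)C(=O)/C=C/[C@@]12O[C@@H](CC1(C)C)C[C@@]2(C)O | intermediate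
25 | (2E)-3-methylpent-2-en-4-yn-1-ol | C#C/C(C)=C/CO | starting material
26 | (2E)-3-methylpent-2-en-4-ynal | C#C/C(C)=C/C=O | intermediate
27 | (triphenyl-λ5-phosphanylidene)acetaldehyde | O=CC=P(c1ccccc1)(c1ccccc1)c1ccccc1 | starting material
28 | (2E,4E)-5-methylhepta-2,4-dien-6-ynal | C#C/C(C)=C/C=C/C=O | intermediate
29 | (3E,5E)-7,7-dimethoxy-3-methylhepta-3,5-dien-1-yne | C#C/C(C)=C/C=C/C(OC)OC | intermediate
30 | (4E,6E)-8,8-dimethoxy-4-methylocta-4,6-dien-2-yn-1-ol | OCC#C/C(C)=C/C=C/C(OC)OC | intermediate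
31 | (2E,4E)-8-bromo-1,1-dimethoxy-5-methylocta-2,4-dien-6-yne | BrCC#C/C(C)=C/C=C/C(OC)OC | intermediate
32 | [(4E,6E)-8,8-dimethoxy-4-methylocta-4,6-dien-2-yn-1-yl]triphenylphosphonium bromide | [Br-].COC(OC)/C=C/C=C(C)/C#CC[P+](c1ccccc1)(c1ccccc1)c1ccccc1 | intermediate
33 | [(4E,6E)-8,8-dimethoxy-4-methylocta-1,2,4,6-tetraen-1-yl]triphenylphosphonium (3E)-4-[(1R,2R,4S)-2-hydroxy-2,6,6-trimethyl-7-oxabicyclo[2.2.1]heptan-1-yl]-2-oxobut-3-enoate (ion pair) | COC(OC)/C=C/C=C(C)/C=C=C[P+](c1ccccc1)(c1ccccc1)c1ccccc1.[O-]C(=O)C(=O)/C=C/[C@@]12O[C@@H](CC1(C)C)C[C@@]2(C)O | intermediate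
34 | (2Z,4E,6E)-8,8-dimethoxy-4-methyl-1-(triphenyl-λ5-phosphanylidene)octa-2,4,6-trien-2-yl (3E)-4-[(1R,2R,4S)-2-hydroxy-2,6,6-trimethyl-7-oxabicyclo[2.2.1]heptan-1-yl]-2-oxobut-3-enoate | COC(OC)/C=C/C=C(C)/C=C(\OC(=O)C(=O)/C=C/[C@@]12O[C@@H](CC1(C)C)C[C@@]2(C)O)C=P(c1ccccc1)(c1ccccc1)c1ccccc1 | intermediate
35 | (5Z)-5-[(2E,4E)-6,6-dimethoxy-2-methylhexa-2,4-dien-1-ylidene]-3-{(E)-2-[(1R,2R,4S)-2-hydroxy-2,6,6-trimethyl-7-oxabicyclo[2.2.1]heptan-1-yl]ethenyl}furan-2(5H)-one | COC(OC)/C=C/C=C(C)/C=C1C=C(/C=C/[C@@]23O[C@@H](CC2(C)C)C[C@@]3(C)O)C(=O)O/1 | intermediate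
36 | (2E,4E,6Z)-6-[4-{(E)-2-[(1R,2R,4S)-2-hydroxy-2,6,6-trimethyl-7-oxabicyclo[2.2.1]heptan-1-yl]ethenyl}-5-oxofuran-2(5H)-ylidene]-5-methylhexa-2,4-dienal | O=C/C=C/C=C(C)/C=C1C=C(/C=C/[C@@]23O[C@@H](CC2(C)C)C[C@@]3(C)O)C(=O)O/1 | intermediate
37 | (5Z)-5-{(2E,4E,6E,8E,10E)-2,9-dimethyl-11-[(3R,4S)-2,6,6-trimethyl-3,4-bis(triethylsilyloxy)cyclohex-1-en-1-yl]undeca-2,4,6,8,10-pentaen-1-ylidene}-3-{(E)-2-[(1R,2R,4S)-2-hydroxy-2,6,6-trimethyl-7-oxabicyclo[2.2.1]heptan-1-yl]ethenyl}furan-2(5H)-one | CC1=C(/C=C/C(C)=C/C=C/C=C/C=C(C)/C=C2C=C(/C=C/[C@@]34O[C@@H](CC3(C)C)C[C@@]4(C)O)C(=O)O/2)C(C)(C)C[C@H](O[Si](CC)(CC)CC)[C@@H]1O[Si](CC)(CC)CC | intermediate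
38 | (5Z)-5-{(2E,4E,6E,8E,10E)-11-[(3R,4S)-3,4-dihydroxy-2,6,6-trimethylcyclohex-1-en-1-yl]-2,9-dimethylundeca-2,4,6,8,10-pentaen-1-ylidene}-3-{(E)-2-[(1R,2R,4S)-2-hydroxy-2,6,6-trimethyl-7-oxabicyclo[2.2.1]heptan-1-yl]ethenyl}furan-2(5H)-one (CNP0216838.1) | CC1=C(/C=C/C(C)=C/C=C/C=C/C=C(C)/C=C2C=C(/C=C/[C@@]34O[C@@H](CC3(C)C)C[C@@]4(C)O)C(=O)O/2)C(C)(C)C[C@H](O)[C@@H]1O | target

**Totals**

Total step count: 29.
Longest linear sequence: 13 steps (13 → 38, steps 11–19 and 26–29).

**Steps most likely to fail**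

1. Step 26 (proposed new method). The propargyl ylide may undergo intermolecular Wittig reaction at the keto group before the carboxylate has added to the allene. The adduct may also rest as the protonated vinylphosphonium salt, or the ylidene may close with incomplete Z control. The fallback uses known chemistry, sets out from 23 and 32 and returns at 35; it makes the C3=C4 bond first and closes the ring at O1–C5. Salt 32 is deprotonated (NaHMDS, THF, −78 °C) and the resulting ylide olefinates the keto group of 23, the ylide substituent ending cis to the ester as is usual for pyruvate-type ketones, to give ethyl (2Z,6E,8E)-2-{(E)-2-[(1R,2R,4S)-2-hydroxy-2,6,6-trimethyl-7-oxabicyclo[2.2.1]heptan-1-yl]ethenyl}-10,10-dimethoxy-6-methyldeca-2,6,8-trien-4-ynoate F1. Saponification (LiOH, THF–H2O, 0 °C) gives the corresponding (2Z)-enynoic acid F2. Silver-catalysed 5-exo-dig lactonisation (AgNO3 cat., acetone, rt; anti addition of the carboxylate across the triple bond) should then give the (5Z)-ylidenebutenolide 35.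

2. Step 28. The phosphonate anion may deprotonate the vinylogous methyl group or attack the lactone of 36 instead of the aldehyde, and the E selectivity at C11′=C12′ may be incomplete. The fallback sets out from 11 and 36 and returns at 37; it replaces the carbanion by a base-free Wittig reaction with thermodynamic stereocorrection. Bromide 11 and PPh3 (toluene, rt) give {(2E,4E)-3-methyl-5-[(3R,4S)-2,6,6-trimethyl-3,4-bis(triethylsilyloxy)cyclohex-1-en-1-yl]penta-2,4-dien-1-yl}triphenylphosphonium bromide F3. This is condensed with 36 in 1,2-epoxybutane at 60 °C, where the ylide is generated without added base. The E/Z mixture at the new double bond is equilibrated to the all-E polyene 37 with catalytic iodine in daylight.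

3. Step 1. Facial discrimination by the oxazaborolidine may be insufficient, because the CH2–CMe2 arm is not much smaller than the alkenyl arm; this would erode the enantiomeric purity at C3′, the only reagent-controlled stereocentre of this half. The fallback sets out from 16 and returns at 6; it takes C3′ from the chiral pool instead and replaces steps 1–5. Allylic oxidation of 16 (CrO3·3,5-dimethylpyrazole, CH2Cl2, −20 °C) gives methyl (4S)-2,6,6-trimethyl-3-oxo-4-(triethylsilyloxy)cyclohex-1-ene-1-carboxylate F4. L-Selectride (THF, −78 °C) reduces this β-substituted enone 1,2 with equatorial attack and should give the cis-alcohol methyl (3R,4S)-3-hydroxy-2,6,6-trimethyl-4-(triethylsilyloxy)cyclohex-1-ene-1-carboxylate F5. Silylation (TESCl, imidazole, DMF) gives methyl (3R,4S)-2,6,6-trimethyl-3,4-bis(triethylsilyloxy)cyclohex-1-ene-1-carboxylate F6, and DIBAL-H reduction gives 6.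

Further compounds
F1 | step 26 | ethyl (2Z,6E,8E)-2-{(E)-2-[(1R,2R,4S)-2-hydroxy-2,6,6-trimethyl-7-oxabicyclo[2.2.1]heptan-1-yl]ethenyl}-10,10-dimethoxy-6-methyldeca-2,6,8-trien-4-ynoate | CCOC(=O)/C(/C=C/[C@@]12O[C@@H](CC1(C)C)C[C@@]2(C)O)=C\C#C/C(C)=C/C=C/C(OC)OC
F2 | step 26 | (2Z,6E,8E)-2-{(E)-2-[(1R,2R,4S)-2-hydroxy-2,6,6-trimethyl-7-oxabicyclo[2.2.1]heptan-1-yl]ethenyl}-10,10-dimethoxy-6-methyldeca-2,6,8-trien-4-ynoic acid | OC(=O)/C(/C=C/[C@@]12O[C@@H](CC1(C)C)C[C@@]2(C)O)=C\C#C/C(C)=C/C=C/C(OC)OC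
F3 | step 28 | {(2E,4E)-3-methyl-5-[(3R,4S)-2,6,6-trimethyl-3,4-bis(triethylsilyloxy)cyclohex-1-en-1-yl]penta-2,4-dien-1-yl}triphenylphosphonium bromide | [Br-].CC1=C(/C=C/C(C)=C/C[P+](c2ccccc2)(c2ccccc2)c2ccccc2)C(C)(C)C[C@H](O[Si](CC)(CC)CC)[C@@H]1O[Si](CC)(CC)CC
F4 | step 1 | methyl (4S)-2,6,6-trimethyl-3-oxo-4-(triethylsilyloxy)cyclohex-1-ene-1-carboxylate | COC(=O)C1=C(C)C(=O)[C@@H](O[Si](CC)(CC)CC)CC1(C)C
F5 | step 1 | methyl (3R,4S)-3-hydroxy-2,6,6-trimethyl-4-(triethylsilyloxy)cyclohex-1-ene-1-carboxylate | COC(=O)C1=C(C)[C@@H](O)[C@@H](O[Si](CC)(CC)CC)CC1(C)C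
F6 | step 1 | methyl (3R,4S)-2,6,6-trimethyl-3,4-bis(triethylsilyloxy)cyclohex-1-ene-1-carboxylate | COC(=O)C1=C(C)[C@@H](O[Si](CC)(CC)CC)[C@@H](O[Si](CC)(CC)CC)CC1(C)C
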